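Assumption: the target is exactly the given SMILES, i.e. (1R,2R,3R,4R,6S,8S,10S)-1-acetoxy-2,8-bis(angeloyloxy)-4-chloro-3,10,11-trihydroxybisabol-7(14)-ene. Bisabolane numbering (ring C1–C6, C7(=C14), C8–C11, ring methyl C15) is used in the step rationales, so in carvone the carbonyl carbon is C2, the α′-CH2 is C1, the isopropenyl-bearing carbon is C6 and the isopropenyl methyl is C8.

## Retrosynthetic overview

1. Target ⇒ 3,4-epoxide bis-angelate (HCl: trans-diaxial chloride opening at C4 plus acetonide loss) ⇒ 2,8-diol (double angeloylation).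
2. C8 carbinol ⇒ 1,3-anti hydroxyl-directed reduction of a C8 enone ⇒ allylic oxidation of the 7(14)-alkene.
3. Key C8–C9 bond ⇒ visible-light, nickel-catalysed decarboxylative allylation of a carvone-derived allylic chloride with a dihydroxy carboxylate.
4. Building blocks: (R)-carvone 1 (ring, C7, C8, C14, C15; its C6 centre controls C1–C4) and L-malic acid 2 (C9–C13 with C10; its C4 carboxyl leaves as CO2).
5. Rings: the carbocycle is bought in 1 and never rebuilt; the only ring made is the 3,4-epoxide (step 4), opened in the last step.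

## Route

Step 1
Reactants: 1 (R)-carvone
Product: 5 trans-6-hydroxycarvone, via silyl dienol ether 3 (not isolated), via silyloxy ketone 4 (not isolated)
Conditions: LiN(iPr)2, THF, −78 °C; Me3SiCl; then mCPBA, NaHCO3, CH2Cl2, −20 °C; 1 M HCl, THF, 0 °C
Reagents that add atoms: mCPBA, OOC(=O)c1cccc(Cl)c1
Why: Rubottom oxidation – the kinetic cross-conjugated dienolate is trapped as its silyl dienol ether, which mCPBA oxidises much faster than the isopropenyl group and from the face opposite the adjacent isopropenyl substituent, so the new C1–O bond is trans to it.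

Step 2
Reactants: 5 trans-6-hydroxycarvone
Product: 7 cis-6-acetoxycarvone, via triflate 6 (not isolated)
Conditions: (CF3SO2)2O, pyridine, CH2Cl2, −78 → −30 °C; then Bu4NOAc, AcOH, MeCN, −30 → 0 °C
Reagents that add atoms: tetrabutylammonium acetate, CC(=O)[O-].CCCC[N+](CCCC)(CCCC)CCCC
Why: Carbonyl-accelerated SN2 displacement of the α-keto triflate by acetate inverts C1 and puts the acetate cis to the isopropenyl group (the contra-steric configuration that direct electrophilic oxygenation does not give), with AcOH buffering and low temperature to suppress epimerisation.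

Step 3
Reactants: 7 cis-6-acetoxycarvone
Product: 8 (1R,2S,6S)-2-hydroxy-3-methyl-6-(prop-1-en-2-yl)cyclohex-3-en-1-yl acetate
Conditions: NaBH4, CeCl3·7H2O, MeOH, −78 °C
Reagents that add atoms: none
Why: Luche reduction – 1,2-selective hydride attack anti to the axial α-acetoxy group (the same axial sense that turns carvone into cis-carveol) gives the C2 alcohol cis to both the acetate and the isopropenyl group.

Step 4
Reactants: 8 all-cis hydroxy acetate
Product: 9 cis-epoxy alcohol
Conditions: VO(acac)2 (3 mol%), t-BuOOH, CH2Cl2, 0 °C → rt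
Reagents that add atoms: tert-butyl hydroperoxide, CC(C)(C)OO
Why: Hydroxyl-directed vanadium-catalysed epoxidation delivers oxygen only to the allylic-alcohol alkene and syn to the C2 hydroxyl, setting C3 and C4 and leaving the isopropenyl alkene untouched.

Step 5
Reactants: 9 cis-epoxy alcohol
Product: 10 allylic chloride
Conditions: Ca(OCl)2, CO2 (solid), CH2Cl2/H2O, 0 °C
Reagents that add atoms: calcium hypochlorite, [Ca+2].[O-]Cl.[O-]Cl
Why: Ene-type allylic chlorination by HOCl (as in the conversion of carvone to 10-chlorocarvone) transfers Cl+ to the terminal carbon of the only nucleophilic alkene left with loss of a methyl proton, giving the 2-substituted allyl chloride without touching any stereocentre.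

Step 6
Reactants: 2 L-malic acid
Product: 11 (S)-2-(2,2-dimethyl-5-oxo-1,3-dioxolan-4-yl)acetic acid
Conditions: Me2C(OMe)2, TsOH (cat.), rt
Reagents that add atoms: 2,2-dimethoxypropane, COC(C)(C)OC
Why: Acetalisation of the α-hydroxy acid as the five-membered dioxolanone differentiates the two carboxyls (the β-carboxyl stays free) and does not involve the stereocentre.

Step 7
Reactants: 11 dioxolanone acid
Product: 12 (S)-4-hydroxy-5,5-dimethyloxolan-2-one
Conditions: MeMgBr (5 equiv), THF, −20 °C → rt; then 2 M HCl, rt
Reagents that add atoms: methylmagnesium bromide, C[Mg]Br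
Why: Double Grignard addition to the dioxolanone carbonyl (the magnesium carboxylate is inert) builds the C11 carbinol with release of acetone, and acidification lactonises the γ-hydroxy acid, the C10 centre being a spectator.

Step 8
Reactants: 10 allylic chloride; 12 (S)-hydroxy lactone
Product: 14 coupled triol, via cesium carboxylate 13 (not isolated)
Conditions: 12 (2.5 equiv), CsOH·H2O, MeOH/H2O, rt, evaporate; then 10, NiCl2·glyme (10 mol%), 4,4′-di-tert-butyl-2,2′-bipyridine (15 mol%), 4CzIPN (3 mol%), DMA, 450 nm LEDs, rt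
Reagents that add atoms: none
Why: Proposed new method: nickel-catalysed, visible-light decarboxylative C(sp3)–C(sp3) allylation of an unprotected, non-stabilised β,γ-dihydroxy carboxylate with a 2-substituted allylic chloride – excited 4CzIPN oxidises the carboxylate, loss of CO2 gives the primary C9 radical, zerovalent nickel ionises the allylic chloride (or any allyl ester it forms with the carboxylate) to a π-allylnickel species that captures the radical far faster than the radical could add to an unactivated alkene, trivalent nickel reductively eliminates the C8–C9 bond and reduced 4CzIPN returns monovalent nickel to the zerovalent state; both allyl termini are CH2, so regiochemistry is degenerate and no stereocentre is made or touched; the closest known reactions are metallaphotoredox decarboxylative alkylation of carboxylic acids with alkyl halides and palladium/photoredox decarboxylative allylation of α-amino acids.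

Step 9
Reactants: 14 coupled triol
Product: 16 β-hydroxy enone, via allylic alcohols 15 (not isolated)
Conditions: SeO2 (20 mol%), t-BuOOH, CH2Cl2, rt; then MnO2 (excess), rt; filter, use crude
Reagents that add atoms: tert-butyl hydroperoxide, CC(C)(C)OO
Why: Selenium dioxide allylic oxidation (ene reaction then [2,3]-shift, CH2 preferred over CH) hydroxylates C8 with the alkene returning to the 7(14) position, and MnO2 then oxidises only this allylic alcohol; the enone is not chromatographed because it can close by oxa-Michael addition or form a hemiketal.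

Step 10
Reactants: 16 β-hydroxy enone
Product: 17 (8S,10S)-anti-diol
Conditions: Me4NBH(OAc)3, MeCN/AcOH (1:1), −30 °C
Reagents that add atoms: none
Why: Evans–Saksena reduction – the C10 alkoxy(diacetoxy)borohydride delivers hydride intramolecularly through a chair-like six-membered transition state, giving the 1,3-anti diol and thus 8S from the malic-acid-derived 10S centre.

Step 11
Reactants: 17 anti-diol
Product: 18 10,11-acetonide
Conditions: Me2C(OMe)2, PPTS (cat.), acetone, rt
Reagents that add atoms: 2,2-dimethoxypropane, COC(C)(C)OC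
Why: Thermodynamic acetalisation takes the 10,11-diol as the five-membered dioxolane rather than the anti-8,10-diol (whose six-membered acetonide needs a twist-boat), leaving only the C2 and C8 hydroxyls free.

Step 12
Reactants: 18 10,11-acetonide
Product: 19 bis-angelate
Conditions: angelic acid, 2,4,6-Cl3C6H2COCl, Et3N, toluene, rt, filter; then 18, toluene, 75 °C
Reagents that add atoms: angelic acid, C/C=C(/C)C(=O)O
Why: Yamaguchi-type esterification with the preformed angelic 2,4,6-trichlorobenzoic mixed anhydride, run without nucleophilic catalyst so the (Z)-alkene does not isomerise to the tiglate, acylates both secondary alcohols and leaves all stereocentres alone.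

Step 13
Reactants: 19 bis-angelate
Product: 20 target CNP0212201.1
Conditions: conc. aq. HCl, THF, 0 °C → rt
Reagents that add atoms: hydrogen chloride, Cl
Why: Acid-mediated epoxide opening by chloride at the secondary C4 in the trans-diaxial (Fürst–Plattner) sense with the C6 side chain equatorial (attack at C3 is further disfavoured by the neighbouring acyloxy group) gives 4-Cl with inversion and 3-OH with retention, and the same aqueous acid hydrolyses the acetonide.

## Compound list

1 | (R)-(−)-carvone, (5R)-2-methyl-5-(prop-1-en-2-yl)cyclohex-2-en-1-one | C=C(C)[C@@H]1CC=C(C)C(=O)C1 | starting material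
2 | L-malic acid, (2S)-2-hydroxybutanedioic acid | OC(=O)C[C@H](O)C(O)=O | starting material
3 | trimethylsilyl dienol ether of 1, (R)-trimethyl{[6-methyl-3-(prop-1-en-2-yl)cyclohexa-1,5-dien-1-yl]oxy}silane | C=C(C)[C@@H]1CC=C(C)C(O[Si](C)(C)C)=C1 | intermediate (not isolated)
4 | (5S,6S)-2-methyl-5-(prop-1-en-2-yl)-6-(trimethylsilyloxy)cyclohex-2-en-1-one, silyloxy trans to isopropenyl | C=C(C)[C@@H]1CC=C(C)C(=O)[C@H]1O[Si](C)(C)C | intermediate (not isolated)
5 | trans-6-hydroxycarvone, (5S,6S)-6-hydroxy-2-methyl-5-(prop-1-en-2-yl)cyclohex-2-en-1-one | C=C(C)[C@@H]1CC=C(C)C(=O)[C@H]1O | intermediate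
6 | triflate of 5, (1S,6S)-3-methyl-2-oxo-6-(prop-1-en-2-yl)cyclohex-3-en-1-yl trifluoromethanesulfonate | C=C(C)[C@@H]1CC=C(C)C(=O)[C@H]1OS(=O)(=O)C(F)(F)F | intermediate (not isolated)
7 | cis-6-acetoxycarvone, (1R,6S)-3-methyl-2-oxo-6-(prop-1-en-2-yl)cyclohex-3-en-1-yl acetate, acetate cis to isopropenyl | C=C(C)[C@@H]1CC=C(C)C(=O)[C@@H]1OC(C)=O | intermediate
8 | (1R,2S,6S)-2-hydroxy-3-methyl-6-(prop-1-en-2-yl)cyclohex-3-en-1-yl acetate; OAc, OH and isopropenyl all cis | C=C(C)[C@@H]1CC=C(C)[C@H](O)[C@@H]1OC(C)=O | intermediate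
9 | 2-hydroxy-1-methyl-4-(prop-1-en-2-yl)-7-oxabicyclo[4.1.0]heptan-3-yl acetate; epoxide O, OH, OAc and isopropenyl all cis, ring methyl trans | C=C(C)[C@@H]1C[C@@H]2O[C@]2(C)[C@H](O)[C@@H]1OC(C)=O | intermediate
10 | 4-(3-chloroprop-1-en-2-yl)-2-hydroxy-1-methyl-7-oxabicyclo[4.1.0]heptan-3-yl acetate; same ring configuration as 9 | C=C(CCl)[C@@H]1C[C@@H]2O[C@]2(C)[C@H](O)[C@@H]1OC(C)=O | intermediate
11 | (S)-2-(2,2-dimethyl-5-oxo-1,3-dioxolan-4-yl)acetic acid | OC(=O)C[C@@H]1OC(C)(C)OC1=O | intermediate
12 | (S)-4-hydroxy-5,5-dimethyloxolan-2-one | O=C1C[C@H](O)C(C)(C)O1 | intermediate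
13 | cesium (S)-3,4-dihydroxy-4-methylpentanoate | [Cs+].[O-]C(=O)C[C@H](O)C(C)(C)O | intermediate (not isolated)
14 | (10S)-1-acetoxy-3,4-epoxybisabol-7(14)-ene-2,10,11-triol; 1-OAc, 2-OH and epoxide O cis to the C6 side chain | C=C(CC[C@H](O)C(C)(C)O)[C@@H]1C[C@@H]2O[C@]2(C)[C@H](O)[C@@H]1OC(C)=O | intermediate
15 | (10S)-1-acetoxy-3,4-epoxybisabol-7(14)-ene-2,8,10,11-tetraol, mixture of C8 epimers | C=C(C(O)C[C@H](O)C(C)(C)O)[C@@H]1C[C@@H]2O[C@]2(C)[C@H](O)[C@@H]1OC(C)=O | intermediate (not isolated)
16 | (10S)-1-acetoxy-3,4-epoxy-2,10,11-trihydroxybisabol-7(14)-en-8-one | C=C(C(=O)C[C@H](O)C(C)(C)O)[C@@H]1C[C@@H]2O[C@]2(C)[C@H](O)[C@@H]1OC(C)=O | intermediate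
17 | (8S,10S)-1-acetoxy-3,4-epoxybisabol-7(14)-ene-2,8,10,11-tetraol, 8,10-anti | C=C([C@H](C[C@H](O)C(C)(C)O)O)[C@@H]1C[C@@H]2O[C@]2(C)[C@H](O)[C@@H]1OC(C)=O | intermediate
18 | 10,11-O-isopropylidene derivative of 17 (2-OH and 8-OH free) | C=C([C@H](C[C@@H]1OC(C)(C)OC1(C)C)O)[C@@H]2C[C@@H]3O[C@]3(C)[C@H](O)[C@@H]2OC(C)=O | intermediate
19 | 2,8-di-O-angeloyl derivative of 18 | C=C([C@H](C[C@@H]1OC(C)(C)OC1(C)C)OC(=O)/C(C)=C\C)[C@@H]2C[C@@H]3O[C@]3(C)[C@H](OC(=O)/C(C)=C\C)[C@@H]2OC(C)=O | intermediate
20 | CNP0212201.1, (1R,2R,3R,4R,6S,8S,10S)-1-acetoxy-2,8-bis(angeloyloxy)-4-chloro-3,10,11-trihydroxybisabol-7(14)-ene | C=C([C@H](C[C@H](O)C(C)(C)O)OC(=O)/C(C)=C\C)[C@@H]1C[C@@H](Cl)[C@](C)(O)[C@H](OC(=O)/C(C)=C\C)[C@@H]1OC(C)=O | target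

## Step count and risks

Total step count: 13. Longest linear sequence: 11 steps (1 → 20 through steps 1–5 and 8–13); steps 6–7 make the side-chain piece.

Three steps most likely to fail:

Step 8 (the proposed new coupling; risks are sluggish oxidation of the non-stabilised carboxylate, allyl homocoupling and β-hydride loss at nickel). Fallback by known chemistry, setting out from 10 and returning at 14: displace the chloride of 10 with PhSO2Na in DMF to give the allyl phenyl sulfone F4, then run the established photoredox decarboxylative radical allylation (addition to the sulfone alkene and loss of the sulfonyl radical) with cesium carboxylate 13 and 4CzIPN under blue light, which gives 14 without any nickel.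

Step 2 (SN2 at a hindered α-keto centre; risks are epimerisation of 7 and elimination). Fallback setting out from 5 and returning at 7, replacing substitution by kinetic protonation: silylate 5 (t-BuMe2SiCl, imidazole) to the trans silyl ether (5S,6S)-6-(tert-butyldimethylsilyloxy)carvone F1; deprotonate at the oxygenated α′-carbon with LiN(iPr)2 at −78 °C and protonate the enolate with AcOH at −78 °C from the face opposite the isopropenyl group to give the cis silyl ether F2; cleave with HF·pyridine to cis-6-hydroxycarvone F3; acetylate (Ac2O, pyridine, 0 °C) to 7.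

Step 12 (two hindered secondary alcohols; risks are angelate-to-tiglate isomerisation and acetyl migration from O1 to O2). Fallback setting out from 18 and returning at 19, building the (Z)-alkenes instead of transferring them: esterify both hydroxyls with 2-[bis(2,2,2-trifluoroethoxy)phosphoryl]propanoic acid (DCC, DMAP, CH2Cl2) to the bis(phosphonopropionate) F5, then Still–Gennari olefination (KN(SiMe3)2, 18-crown-6, THF, −78 °C, acetaldehyde) to give the two (Z)-2-methylbut-2-enoates of 19.

Further compounds
F1 | step 2 | (5S,6S)-6-(tert-butyldimethylsilyloxy)-2-methyl-5-(prop-1-en-2-yl)cyclohex-2-en-1-one (silyloxy trans to isopropenyl) | C=C(C)[C@@H]1CC=C(C)C(=O)[C@H]1O[Si](C)(C)C(C)(C)C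
F2 | step 2 | (5S,6R)-6-(tert-butyldimethylsilyloxy)-2-methyl-5-(prop-1-en-2-yl)cyclohex-2-en-1-one (silyloxy cis to isopropenyl) | C=C(C)[C@@H]1CC=C(C)C(=O)[C@@H]1O[Si](C)(C)C(C)(C)C
F3 | step 2 | cis-6-hydroxycarvone, (5S,6R)-6-hydroxy-2-methyl-5-(prop-1-en-2-yl)cyclohex-2-en-1-one | C=C(C)[C@@H]1CC=C(C)C(=O)[C@@H]1O
F4 | step 8 | 2-hydroxy-1-methyl-4-[3-(phenylsulfonyl)prop-1-en-2-yl]-7-oxabicyclo[4.1.0]heptan-3-yl acetate, ring configuration as in 10 | C=C(CS(=O)(=O)c1ccccc1)[C@@H]1C[C@@H]2O[C@]2(C)[C@H](O)[C@@H]1OC(C)=O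
F5 | step 12 | 2,8-bis-O-{2-[bis(2,2,2-trifluoroethoxy)phosphoryl]propanoyl} derivative of 18 (phosphonate α-carbons unassigned) | C=C([C@H](C[C@@H]1OC(C)(C)OC1(C)C)OC(=O)C(C)P(=O)(OCC(F)(F)F)OCC(F)(F)F)[C@@H]2C[C@@H]3O[C@]3(C)[C@H](OC(=O)C(C)P(=O)(OCC(F)(F)F)OCC(F)(F)F)[C@@H]2OC(C)=O
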